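| setting | violet | red | teal | Thursday's | Friday's | Sunday's | Monday's |
|---|---|---|---|---|---|---|---|
| starting material | 20 mM | 28 mM | 44 mM | 20 mM | 20 mM | 20 mM | 20 mM (fed, over 8.0 d) |
| coupling partner | 12 mM | 12 mM | 12 mM | 12.0 mM (fed, over 8.0 d) | 12.0 mM (fed, over 8.0 d) | 12.0 mM | 12.0 mM |
| second substrate | 10 mM | 10 mM | 10 mM | 10.0 mM | 10.0 mM | 10.0 mM | 10.0 mM |
| temperature | 20 °C | 31 °C | 20 °C | 25 °C |  |  | 25 °C |
| remark | run made earlier | run made earlier | run made earlier | all else is in the flask from the start; the feed brings no volume worth counting | the addition at 5 °C, then warmed to 25 °C; the feed brings no volume worth counting | everything together at the start at 5 °C, warmed to 25 °C at 8.0 d | all else is in the flask from the start; the feed brings no volume worth counting |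
| time |  |  |  | 12 d | 12 d | 12 d | 12 d |

| run | time / d | cross product / % | target / % |
|---|---|---|---|
| violet | 0.625 | 27 | 21 |
| violet | 0.833 | 33 | 22 |
| violet | 1.25 | 35 | 24 |
| violet | 2.08 | 39 | 27 |
| violet | 3.00 | 41 | 30 |
| violet | 5.00 | 40 | 31 |
| violet | 8.00 | 41 | 36 |
| red | 1.25 | 30 | 27 |
| red | 3.00 | 37 | 25 |
| red | 4.00 | 30 | 26 |
| red | 6.00 | 34 | 22 |
| red | 8.00 | 35 | 19 |
| red | 10.0 | 33 | 21 |
| teal | 1.25 | 20 | 16 |
| teal | 3.00 | 19 | 15 |
| teal | 4.00 | 21 | 13 |
| teal | 6.00 | 23 | 12 |
| teal | 8.00 | 16 | 10 |
| teal | 10.0 | 22 | 8 |

(readings scatter by 2 percentage points)

- percent here means starting material units held: one side product or self-condensation product counts as two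
- steps thought possible: starting material + coupling partner -> target; second substrate + coupling partner -> second product; starting material + second substrate -> cross product; starting material + target -> side product; 2 starting material -> self-condensation product; starting material <-> dormant form

- the flask that comes out highest in amount of cross product, in percent of the starting material charged; "all alike" if 1.5 percentage points covers them all (Thursday's / Friday's / Sunday's / Monday's / all alike)
- amount of cross product at the end, in percent of the starting material charged, Thursday's
- amount of cross product at the end, in percent of the starting material charged, Friday's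
- amount of cross product at the end, in percent of the starting material charged, Sunday's
- amount of cross product at the end, in percent of the starting material charged, Monday's

- Compare violet with the even case, in which second substrate takes starting material and coupling partner alike and splits in the ratio of their charges: that case gives cross product 31.2% of the charge, and violet's last reading, 41% at 8.00 d, is higher than that.
- Measure the excess from that reading: divide cross product over second product, taking second product as the remainder of second substrate, by starting material over partner, and get 2.73, where the even case is 1.
- Turn to Thursday's, and let second substrate live as long as violet's cross product needs to read 39%, namely 2.08 d, though Thursday's runs warmer; by then 26.0% of the partner, about a quarter, has come in.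
- Put that fraction in place of the partner's charge: the odds become 17.5, so Thursday's cross product comes to 47.3%, below the ceiling of 50.0%, which is second substrate's charge as cross product, with second substrate the limiting reagent.
- Reforge the weak link, that one reading, since second product enters as a small remainder: the mean of violet's plateau readings from 3.00 d to 8.00 d is 40.7%, and this gives the preference, the selectivity factor of starting material over partner for second substrate, as 2.61.
- Commit to 47.2% for Thursday's, and give Friday's, with the same feed, the same figure in this reckoning, which holds one preference read at one temperature and so does not part those two flasks.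
- Give Sunday's, with the partner's whole charge in from the start as in violet, the reckoned 40.7%, lower than Thursday's figure, and expect Monday's at the bottom, as it turns the ratio round, with the partner's charge standing against a trickle of starting material.
- Set beside this the forecast: Thursday's highest, at 46%, then Friday's 44%, Sunday's 40% and Monday's 15%, with the words “Feeding the partner (Thursday's) suppresses this loss”.
- Read the flasks: Thursday's 49.5%, Friday's 45.6%, Sunday's 39.4% and Monday's 17.8%, so Thursday's stands highest.

    starting material + coupling partner → target (k = 4.19 M⁻¹ h⁻¹, Ea = 59.0 kJ mol⁻¹)
    second substrate + coupling partner → second product (k = 2.75 M⁻¹ h⁻¹, Ea = 60.0 kJ mol⁻¹)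
    starting material + second substrate → cross product (k = 13.7 M⁻¹ h⁻¹, Ea = 67.0 kJ mol⁻¹)
    starting material + target → side product (k = 0.684 M⁻¹ h⁻¹, Ea = 60.0 kJ mol⁻¹)
    2 starting material → self-condensation product (k = 0.00218 M⁻¹ h⁻¹, Ea = 97.0 kJ mol⁻¹)
    starting material ⇌ dormant form (K = 0.577, k = 1.08 h⁻¹, Ea = 99.0 kJ mol⁻¹, ΔH = −16.0 kJ mol⁻¹)
    (constants at 25 °C)

- Compare Thursday's with Monday's: the gap of 32 percentage points shrinks to 0.87 points without the loss of second substrate to second product, and to 7.2 points without the backward run from dormant form, which is a part of the story; the two act together. Carry the preference into Monday's: a mean starting material of 14.4% of the charge over 8.0 d, set against the partner's charge, gives 19.3%, against the 17.8% above.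
- Move Thursday's figure by changing the charge: at 50 mM of starting material the same reckoning gives 19.5% of that larger charge, and the computed flask gives 20.0%.

The earlier runs and the new flask are simulated from invented constants.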